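Cedar stalls near 0.00897 M of target after 1.25 d, and its reagent charge was 0.0089 M. So you get one target per reagent, and reagent is the limiting reagent there. You now want the row for the new flasks.

| flask | substrate | reagent | free catalyst | remark | time |
|---|---|---|---|---|---|
| cedar | 0.078 M | 0.0089 M | 0.39 mM | run made earlier |  |
| birch | 0.078 M | 0.042 M | 0.39 mM | run made earlier |  |
| elm | 0.078 M | 0.13 M | 0.39 mM | run made earlier |  |
| ochre | 0.078 M | 0.0100 M | 0.39 mM |  | 6.0 d |
| amber | 0.078 M | 0.0200 M | 0.39 mM |  | 6.0 d |
| green | 0.078 M | 0.0400 M | 0.39 mM |  | 6.0 d |
| grey | 0.078 M | 0.0800 M | 0.39 mM |  | 6.0 d |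
| blue | 0.078 M | 0.150 M | 0.39 mM |  | 6.0 d |

| run | time / d | target / % | substrate / % |
|---|---|---|---|
| cedar | 0.250 | 3.8 | 95.9 |
| cedar | 0.500 | 7.4 | 93.9 |
| cedar | 1.25 | 11.5 | 89.4 |
| cedar | 3.00 | 10.7 | 88.1 |
| birch | 0.250 | 4.4 | 95.0 |
| birch | 0.500 | 8.3 | 90.8 |
| birch | 1.25 | 21.9 | 76.7 |
| birch | 3.00 | 44.6 | 52.6 |
| elm | 0.833 | 14.0 | 82.9 |
| elm | 1.67 | 26.5 | 66.7 |
| elm | 2.50 | 33.2 | 53.9 |
| elm | 3.00 | 38.4 | 45.2 |

(standard deviation of a reading: 0.5 percentage points)

- steps under discussion: reagent + free catalyst -> catalyst intermediate A; catalyst intermediate A -> catalyst intermediate B; substrate + catalyst intermediate B -> catalyst intermediate C; catalyst intermediate C <-> released group + catalyst intermediate D; catalyst intermediate D <-> catalyst intermediate E; catalyst intermediate E -> free catalyst + target; reagent + target -> over-reaction product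
- "hardly changes" means that all values lie within two and a half points (for a concentration: within two and a half percent of the largest)

- [target] at the end for ochre, amber, green, grey, blue, in this order
- the course of these numbers from the first flask to the last (rises, then falls / falls all the way / rises all the way / hardly changes / falls, then rises)

Take the main step first. Birch loses substrate at 0.0123 M d⁻¹, so 6.0 d at that pace reaches 0.0739 M. With this step on its own, each new flask turns its reagent into target up to that reach, and the row rises and flattens.

Now add the over-reaction, where reagent eats target. In elm at 3.00 d, 0.0128 M of the substrate is neither left nor target, and you book it as over-reaction product. Over that time, elm's target averages about 0.0150 M. Counting one reagent per substrate lost and one per over-reaction product, elm's reagent stands near 0.0745 M at the end and averages about 0.102 M. At a steady reagent level this wear is pseudo-first-order. So call the time in which wear halves the target the life of target. Read from elm, it is 2.43 d at that mean level, and it shrinks as reagent grows. At blue's charge it is 1.66 d, shorter than 6.0 d. So I expect blue to lose much of its target, and the row to rise, then fall.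

Last come the catalyst steps. The catalyst charge of 0.39 mM is far less than ochre's reagent, so I leave them inside the steady pace, and they add nothing to my reckoning.

The forecast gave 0.0098 M, 0.0193 M, 0.0358 M, 0.056 M and 0.036 M, so rises, then falls. It held that “The rate barely depends on reagent until the reagent is nearly gone”. My reckoning gives the same shape and no row of its own.

The flasks give 0.00990 M, 0.0194 M, 0.0361 M, 0.0553 M and 0.0383 M, so rises, then falls.

    reagent + free catalyst → catalyst intermediate A (k = 540 L mol⁻¹ h⁻¹)
    catalyst intermediate A → catalyst intermediate B (k = 6.50 h⁻¹)
    substrate + catalyst intermediate B → catalyst intermediate C (k = 160 L mol⁻¹ h⁻¹)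
    catalyst intermediate C ⇌ released group + catalyst intermediate D (K = 0.0260 M, k = 7.10 h⁻¹)
    catalyst intermediate D ⇌ catalyst intermediate E (K = 2.90, k = 42.0 h⁻¹)
    catalyst intermediate E → free catalyst + target (k = 8.70 h⁻¹)
    reagent + target → over-reaction product (k = 0.110 L mol⁻¹ h⁻¹)

Blue shows the turn. Its life of target at charge is 1.66 d, and it ends with over-reaction product at 41.7% of the substrate charged. The over-reaction is part of the reason for the fall: without it, blue gives 0.0710 M in place of 0.0383 M, the shape of the row changes, and the forecast would be wrong. Ochre stands at the other end. Its life of target at charge is 24.9 d, longer than 6.0 d, and it ends with over-reaction product at 0.0636%. In ochre, the falling level of reagent is the largest single effect: with reagent held at its charge, ochre gives 0.0574 M in place of 0.00990 M.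

The readings were generated by integration on assumed constants, noise included.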